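**Strategy.** Ring C is taken apart at C4a–C4, C4–C3 and O1–C2. C4 is an isolated carbonyl carbon flanked by C4a of ring A and by the C3–C2 unit that carries ring B, so it can be supplied as carbon monoxide between an ortho-iodophenol (ring A, O1 already in place) and an arylacetylene (C3, C2, ring B). One palladium-catalysed operation joins the three pieces and closes ring C as an achiral flavone; C2 is then set by a single asymmetric conjugate reduction, and mild acid frees the phenols. The ring A precursor is a symmetric para-prenyl phloroglucinol bis-MOM ether iodinated next to its only free hydroxyl, which fixes the prenyl group at C6.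

Key step: step 9

Assumption: prenyl = 3-methylbut-2-en-1-yl, MOM = methoxymethyl, TIPS = tri(propan-2-yl)silyl; the ligand antipode named in step 10 is assigned by analogy with chiral copper hydride reductions of cyclic β-substituted enones and is to be confirmed on parent flavone, the mirror-image ligand being used if hydride is delivered to the other face of C2.

Step 1
Reactants: 1 phloroglucinol
Product: 2 3,5-bis(methoxymethoxy)phenol
Conditions: MOMCl (2.1 equiv), i-Pr2NEt, DMF, 0 °C to rt
Reagents that add atoms: chloromethyl methyl ether (MOMCl), COCCl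
Why: Williamson-type O-alkylation of the phenoxide with the reactive α-chloro ether (MOM protection) is statistical at about two equivalents, so the bis-ether should be the main fraction and is separated by chromatography from the mono-ether (recycled) and the tris-ether.

Step 2
Reactants: 2 3,5-bis(methoxymethoxy)phenol
Product: 3 [3,5-bis(methoxymethoxy)phenoxy]tri(propan-2-yl)silane
Conditions: TIPSCl, imidazole, DMF, rt
Reagents that add atoms: chlorotri(propan-2-yl)silane (TIPSCl), CC(C)[Si](Cl)(C(C)C)C(C)C
Why: Imidazole-promoted O-silylation of the only free phenol installs a bulky, base-stable silyl ether that marks this oxygen as the future O1 and is a poor director of metalation.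

Step 3
Reactants: 3 [3,5-bis(methoxymethoxy)phenoxy]tri(propan-2-yl)silane; 4 prenyl bromide (1-bromo-3-methylbut-2-ene)
Product: 6 [3,5-bis(methoxymethoxy)-4-(3-methylbut-2-en-1-yl)phenoxy]tri(propan-2-yl)silane, via aryllithium 5 (not isolated)
Conditions: n-BuLi, THF, 0 °C; then prenyl bromide, –78 °C to rt
Reagents that add atoms: none
Why: Directed ortho-metalation, in which the proton between the two MOM ethers is the most acidic and doubly chelated one, should give aryllithium 5 alone, and this is alkylated at the primary carbon of the allylic bromide (SN2).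

Step 4
Reactants: 6 [3,5-bis(methoxymethoxy)-4-(3-methylbut-2-en-1-yl)phenoxy]tri(propan-2-yl)silane
Product: 7 3,5-bis(methoxymethoxy)-4-(3-methylbut-2-en-1-yl)phenol
Conditions: TBAF, AcOH, THF, 0 °C to rt
Reagents that add atoms: none
Why: Fluoride-driven cleavage of the aryl silyl ether, buffered with acetic acid, should free the phenol para to the prenyl group without touching the MOM ethers or the alkene.

Step 5
Reactants: 7 3,5-bis(methoxymethoxy)-4-(3-methylbut-2-en-1-yl)phenol
Product: 8 2-iodo-3,5-bis(methoxymethoxy)-4-(3-methylbut-2-en-1-yl)phenol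
Conditions: I2 (1.0 equiv), NaHCO3, THF/H2O, 0 °C
Reagents that add atoms: iodine, II
Why: Electrophilic aromatic iodination of the phenolate should give a single mono-iodide, because the two positions ortho to the free hydroxyl are equivalent by symmetry and so strongly activated that one equivalent of iodine is consumed there before it can engage the trisubstituted alkene.

Step 6
Reactants: 9 4-hydroxybenzaldehyde; 4 prenyl bromide (1-bromo-3-methylbut-2-ene)
Product: 10 4-hydroxy-3-(3-methylbut-2-en-1-yl)benzaldehyde
Conditions: KOH, H2O, rt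
Reagents that add atoms: none
Why: Ortho C-alkylation of the ambident phenoxide in water, where hydrogen bonding to oxygen holds back O-alkylation, is the established direct entry to ortho-prenyl phenols, although only a modest yield is to be expected after removal of the O-prenyl ether and the bis-prenylated phenol.

Step 7
Reactants: 10 4-hydroxy-3-(3-methylbut-2-en-1-yl)benzaldehyde
Product: 11 4-(methoxymethoxy)-3-(3-methylbut-2-en-1-yl)benzaldehyde
Conditions: MOMCl, i-Pr2NEt, CH2Cl2, 0 °C to rt
Reagents that add atoms: chloromethyl methyl ether (MOMCl), COCCl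
Why: Williamson-type O-alkylation (MOM protection) of the acidic para-formyl phenol should be clean and gives ring B the same acetal protection as ring A.

Step 8
Reactants: 11 4-(methoxymethoxy)-3-(3-methylbut-2-en-1-yl)benzaldehyde
Product: 12 4-ethynyl-1-(methoxymethoxy)-2-(3-methylbut-2-en-1-yl)benzene
Conditions: Ohira–Bestmann reagent, K2CO3, MeOH, rt
Reagents that add atoms: dimethyl (1-diazo-2-oxopropyl)phosphonate (Ohira–Bestmann reagent), CC(=O)C(=[N+]=[N-])P(=O)(OC)OC
Why: In this Seyferth–Gilbert homologation (Ohira–Bestmann variant), methanolysis of the reagent releases the diazomethylphosphonate anion, which adds to the non-enolisable aldehyde, eliminates phosphate in the Horner–Wadsworth–Emmons manner and loses nitrogen, and the resulting alkylidene carbene gives the terminal alkyne by 1,2-hydride shift under conditions that leave MOM ether and prenyl group alone.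

Step 9
Reactants: 8 2-iodo-3,5-bis(methoxymethoxy)-4-(3-methylbut-2-en-1-yl)phenol; 12 4-ethynyl-1-(methoxymethoxy)-2-(3-methylbut-2-en-1-yl)benzene; 13 carbon monoxide
Product: 16 5,7-bis(methoxymethoxy)-2-[4-(methoxymethoxy)-3-(3-methylbut-2-en-1-yl)phenyl]-6-(3-methylbut-2-en-1-yl)-4H-chromen-4-one, via ynone 14 (not isolated), via enaminone 15 (not isolated)
Conditions: PdCl2(PPh3)2 (5 mol%), CO (20 bar), Et2NH, 100 °C
Reagents that add atoms: none
Why: Zerovalent palladium, formed in the flask from PdCl2(PPh3)2, inserts into the C–I bond of 8, CO then inserts to give an aroyl palladium species, and amine-assisted, copper-free coupling with alkyne 12 forms C4a–C4 and C4–C3 in ynone 14. Diethylamine adds to the ynone to give enaminone 15, and the neighbouring phenol displaces the amine by addition–elimination, forming O1–C2 and closing ring C in a net 6-endo-dig oxa-Michael sense. The closest known reaction type is the palladium-catalysed carbonylative Sonogashira coupling–annulation of ortho-iodophenols, carbon monoxide and terminal arylacetylenes to flavones. No stereocentre is formed. Two selectivities are needed: carbonylation before alkynylation (otherwise a 2-arylbenzofuran results), which CO pressure, the absence of copper and the electron-rich, doubly ortho-substituted aryl palladium intermediate favour, and six- over five-membered closure (flavone, not aurone), which the enaminone pathway enforces because the amine marks C2 as the electrophilic carbon. The place of the prenyl group at C6 is fixed beforehand, since iodine lies next to the only free hydroxyl of a symmetric ring.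

Step 10
Reactants: 16 5,7-bis(methoxymethoxy)-2-[4-(methoxymethoxy)-3-(3-methylbut-2-en-1-yl)phenyl]-6-(3-methylbut-2-en-1-yl)-4H-chromen-4-one
Product: 18 (2S)-5,7-bis(methoxymethoxy)-2-[4-(methoxymethoxy)-3-(3-methylbut-2-en-1-yl)phenyl]-6-(3-methylbut-2-en-1-yl)-2,3-dihydro-4H-chromen-4-one, via silyl enol ether 17 (not isolated)
Conditions: Cu(OAc)2·H2O (5 mol%), (S)-DTBM-SEGPHOS (5.5 mol%), (EtO)2MeSiH, toluene, 0 °C to rt; then TBAF, AcOH, THF, 0 °C
Reagents that add atoms: none
Why: In this asymmetric conjugate reduction by a bisphosphine-ligated monovalent copper hydride, the Cu–H adds hydride to C2 from the face selected by the chiral pocket of the ligand (this sets the 2S centre), the copper enolate is trapped by the silane as silyl enol ether 17, which shields the carbonyl from 1,2-reduction and the ring from E1cB opening, and buffered fluoride then releases the ketone without epimerising C2; the unactivated prenyl alkenes and the MOM ethers are inert to copper hydride.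

Step 11
Reactants: 18 (2S)-5,7-bis(methoxymethoxy)-2-[4-(methoxymethoxy)-3-(3-methylbut-2-en-1-yl)phenyl]-6-(3-methylbut-2-en-1-yl)-2,3-dihydro-4H-chromen-4-one
Product: 19 (2S)-5,7-dihydroxy-2-[4-hydroxy-3-(3-methylbut-2-en-1-yl)phenyl]-6-(3-methylbut-2-en-1-yl)-2,3-dihydro-4H-chromen-4-one
Conditions: 3 M aq. HCl, MeOH, 40 °C
Reagents that add atoms: none
Why: Acid-catalysed acetal exchange (MOM cleavage) passes the three methoxymethyl groups to methanol under the conditions customary for prenylated flavanones, and stopping at full conversion should forestall chroman formation from the ortho-prenyl phenols, while ring opening at C2 is slow in mild acid so the configuration should be kept.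

**Compound list**

1 | phloroglucinol (benzene-1,3,5-triol) | Oc1cc(O)cc(O)c1 | starting material
2 | 3,5-bis(methoxymethoxy)phenol | COCOc1cc(O)cc(OCOC)c1 | intermediate
3 | [3,5-bis(methoxymethoxy)phenoxy]tri(propan-2-yl)silane | COCOc1cc(O[Si](C(C)C)(C(C)C)C(C)C)cc(OCOC)c1 | intermediate
4 | prenyl bromide (1-bromo-3-methylbut-2-ene) | CC(C)=CCBr | starting material
5 | [2,6-bis(methoxymethoxy)-4-{[tri(propan-2-yl)silyl]oxy}phenyl]lithium | [Li]c1c(OCOC)cc(O[Si](C(C)C)(C(C)C)C(C)C)cc1OCOC | intermediate
6 | [3,5-bis(methoxymethoxy)-4-(3-methylbut-2-en-1-yl)phenoxy]tri(propan-2-yl)silane | CC(C)=CCc1c(OCOC)cc(O[Si](C(C)C)(C(C)C)C(C)C)cc1OCOC | intermediate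
7 | 3,5-bis(methoxymethoxy)-4-(3-methylbut-2-en-1-yl)phenol | CC(C)=CCc1c(OCOC)cc(O)cc1OCOC | intermediate
8 | 2-iodo-3,5-bis(methoxymethoxy)-4-(3-methylbut-2-en-1-yl)phenol | Oc1cc(OCOC)c(CC=C(C)C)c(OCOC)c1I | intermediate
9 | 4-hydroxybenzaldehyde | O=Cc1ccc(O)cc1 | starting material
10 | 4-hydroxy-3-(3-methylbut-2-en-1-yl)benzaldehyde | CC(C)=CCc1cc(C=O)ccc1O | intermediate
11 | 4-(methoxymethoxy)-3-(3-methylbut-2-en-1-yl)benzaldehyde | CC(C)=CCc1cc(C=O)ccc1OCOC | intermediate
12 | 4-ethynyl-1-(methoxymethoxy)-2-(3-methylbut-2-en-1-yl)benzene | C#Cc1ccc(OCOC)c(CC=C(C)C)c1 | intermediate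
13 | carbon monoxide | [C-]#[O+] | starting material
14 | 1-[6-hydroxy-2,4-bis(methoxymethoxy)-3-(3-methylbut-2-en-1-yl)phenyl]-3-[4-(methoxymethoxy)-3-(3-methylbut-2-en-1-yl)phenyl]prop-2-yn-1-one | O=C(C#Cc1ccc(OCOC)c(CC=C(C)C)c1)c1c(O)cc(OCOC)c(CC=C(C)C)c1OCOC | intermediate
15 | (E)-3-(diethylamino)-1-[6-hydroxy-2,4-bis(methoxymethoxy)-3-(3-methylbut-2-en-1-yl)phenyl]-3-[4-(methoxymethoxy)-3-(3-methylbut-2-en-1-yl)phenyl]prop-2-en-1-one | O=C(/C=C(/N(CC)CC)c1ccc(OCOC)c(CC=C(C)C)c1)c1c(O)cc(OCOC)c(CC=C(C)C)c1OCOC | intermediate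
16 | 5,7-bis(methoxymethoxy)-2-[4-(methoxymethoxy)-3-(3-methylbut-2-en-1-yl)phenyl]-6-(3-methylbut-2-en-1-yl)-4H-chromen-4-one | CC(C)=CCc1cc(-c2cc(=O)c3c(cc(OCOC)c(CC=C(C)C)c3OCOC)o2)ccc1OCOC | intermediate
17 | (2S)-4-{[diethoxy(methyl)silyl]oxy}-5,7-bis(methoxymethoxy)-2-[4-(methoxymethoxy)-3-(3-methylbut-2-en-1-yl)phenyl]-6-(3-methylbut-2-en-1-yl)-2H-chromene | CC(C)=CCc1cc([C@@H]2C=C(O[Si](C)(OCC)OCC)c3c(cc(OCOC)c(CC=C(C)C)c3OCOC)O2)ccc1OCOC | intermediate
18 | (2S)-5,7-bis(methoxymethoxy)-2-[4-(methoxymethoxy)-3-(3-methylbut-2-en-1-yl)phenyl]-6-(3-methylbut-2-en-1-yl)-2,3-dihydro-4H-chromen-4-one | CC(C)=CCc1cc([C@@H]2CC(=O)c3c(cc(OCOC)c(CC=C(C)C)c3OCOC)O2)ccc1OCOC | intermediate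
19 | (2S)-5,7-dihydroxy-2-[4-hydroxy-3-(3-methylbut-2-en-1-yl)phenyl]-6-(3-methylbut-2-en-1-yl)-2,3-dihydro-4H-chromen-4-one | CC(C)=CCc1cc([C@@H]2CC(=O)c3c(cc(O)c(CC=C(C)C)c3O)O2)ccc1O | target

**Step count.** Total: 11 steps. Longest linear sequence: 8 steps (steps 1, 2, 3, 4, 5, 9, 10, 11); the ring B branch (steps 6 to 8) has 3 steps.

**Steps most likely to fail**

1. Step 9. What may go wrong: oxidative addition at the doubly ortho-oxygenated carbon may be slow, the alkyne may couple before CO inserts, or diethylamine may capture the aroyl palladium species as an amide. The fallback builds the same ynone stepwise without palladium; it sets out from phenol 7 and alkyne 12 and comes back to the route at ynone 14. Phenol 7 is formylated at one of its two equivalent ortho positions (MgCl2, Et3N, paraformaldehyde, MeCN, reflux) to give 6-hydroxy-2,4-bis(methoxymethoxy)-3-(3-methylbut-2-en-1-yl)benzaldehyde F1. Alkyne 12 is deprotonated (n-BuLi, THF, –78 °C) to the lithium acetylide F2, of which 2.5 equivalents are added to F1; quenching with aq. NH4Cl gives the racemic propargylic alcohol F3. Activated MnO2 (CH2Cl2, rt) oxidises the benzylic, propargylic carbinol of F3 to ynone 14. Diethylamine (EtOH, rt to 50 °C) then closes 14 through 15 to flavone 16, as in the second half of step 9.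

2. Step 10. What may go wrong: the catalyst may discriminate poorly between the two faces of the flat C2=C3 bond, or the enantiomeric purity may erode through ring opening of the enolate on work-up. The fallback replaces induction by resolution; it sets out from flavone 16 and comes back at flavanone 18. Flavone 16 is reduced with an achiral bisphosphine copper hydride (Cu(OAc)2·H2O, 1,2-bis(diphenylphosphino)benzene, (EtO)2MeSiH, toluene, rt) to the racemic silyl enol ether F4, which buffered TBAF (AcOH, THF, 0 °C) converts into the racemic flavanone F5. Preparative chromatography on a chiral stationary phase (amylose or cellulose carbamate) separates (2S)-flavanone 18 from the (2R)-flavanone F6. F6 is returned to F5 by base-mediated ring opening and re-closure (NaOAc, EtOH, reflux) and separated again.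

3. Step 5. What may go wrong: electrophilic iodine may attack the prenyl double bond, with participation of a neighbouring MOM oxygen, or a second iodination may occur at the other ortho position. The fallback places the iodine by directed metalation before the phenol is freed; it sets out from silyl ether 6 and comes back at iodophenol 8. Silyl ether 6 is lithiated at the ring position between the silyl ether and a MOM ether (n-BuLi, TMEDA, THF, –78 to –20 °C) to the aryllithium F7, which is quenched with I2 at –78 °C to give the iodo silyl ether F8. Buffered TBAF (AcOH, THF, 0 °C) then frees iodophenol 8.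

**Further compounds**

F1 | step 9 | 6-hydroxy-2,4-bis(methoxymethoxy)-3-(3-methylbut-2-en-1-yl)benzaldehyde | O=Cc1c(O)cc(OCOC)c(CC=C(C)C)c1OCOC
F2 | step 9 | lithium {[4-(methoxymethoxy)-3-(3-methylbut-2-en-1-yl)phenyl]ethynide} | [Li]C#Cc1ccc(OCOC)c(CC=C(C)C)c1
F3 | step 9 | racemic 1-[6-hydroxy-2,4-bis(methoxymethoxy)-3-(3-methylbut-2-en-1-yl)phenyl]-3-[4-(methoxymethoxy)-3-(3-methylbut-2-en-1-yl)phenyl]prop-2-yn-1-ol | OC(C#Cc1ccc(OCOC)c(CC=C(C)C)c1)c1c(O)cc(OCOC)c(CC=C(C)C)c1OCOC
F4 | step 10 | racemic 4-{[diethoxy(methyl)silyl]oxy}-5,7-bis(methoxymethoxy)-2-[4-(methoxymethoxy)-3-(3-methylbut-2-en-1-yl)phenyl]-6-(3-methylbut-2-en-1-yl)-2H-chromene | CC(C)=CCc1cc(C2C=C(O[Si](C)(OCC)OCC)c3c(cc(OCOC)c(CC=C(C)C)c3OCOC)O2)ccc1OCOC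
F5 | step 10 | racemic 5,7-bis(methoxymethoxy)-2-[4-(methoxymethoxy)-3-(3-methylbut-2-en-1-yl)phenyl]-6-(3-methylbut-2-en-1-yl)-2,3-dihydro-4H-chromen-4-one | CC(C)=CCc1cc(C2CC(=O)c3c(cc(OCOC)c(CC=C(C)C)c3OCOC)O2)ccc1OCOC
F6 | step 10 | (2R)-5,7-bis(methoxymethoxy)-2-[4-(methoxymethoxy)-3-(3-methylbut-2-en-1-yl)phenyl]-6-(3-methylbut-2-en-1-yl)-2,3-dihydro-4H-chromen-4-one | CC(C)=CCc1cc([C@H]2CC(=O)c3c(cc(OCOC)c(CC=C(C)C)c3OCOC)O2)ccc1OCOC
F7 | step 5 | [2,4-bis(methoxymethoxy)-3-(3-methylbut-2-en-1-yl)-6-{[tri(propan-2-yl)silyl]oxy}phenyl]lithium | [Li]c1c(O[Si](C(C)C)(C(C)C)C(C)C)cc(OCOC)c(CC=C(C)C)c1OCOC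
F8 | step 5 | [2-iodo-3,5-bis(methoxymethoxy)-4-(3-methylbut-2-en-1-yl)phenoxy]tri(propan-2-yl)silane | Ic1c(O[Si](C(C)C)(C(C)C)C(C)C)cc(OCOC)c(CC=C(C)C)c1OCOC
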